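**Retrosynthetic overview**

1. The all-E C40 chain is cut at C11=C12 and C11'=C12' (two Wittig reactions): ring B C15 phosphonium salt + (2E,4E,6E)-2,7-dimethylocta-2,4,6-trienedial + ring A C15 phosphonium salt.
2. The ring B C15 unit comes from a bridged bicyclic hydroxy lactone (lactone carbonyl = C7, lactone oxygen = O3), opened by half-reduction and Horner–Wadsworth–Emmons olefination.
3. The bicyclic lactone comes from an open-chain hydroxy diketo ester in one operation: lactonisation plus SmI2 ketyl–ketone coupling closes the lactone ring and carbocycle B together and sets C5 and C6 from C3. C3 is set by an (S)-proline aldol of acetone.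
4. The ring A C15 unit comes from (4R,6R)-actinol and (E)-3-methylpent-2-en-4-yn-1-ol (alkynylation, dehydration). Ring A is not built; it is carried from actinol.
5. Ring order: lactone ring and ring B in the same operation (step 4); the lactone ring is opened again in step 5; ring A is present from the start of its branch.

Assumption: atoms are named by carotenoid numbering (ring B = triol ring C1–C6 with chain C7–C15, primed numbers for the ring A half), and only isolated products are counted as steps.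

**Route**

Step 1
Reactants: 1 ethyl 3-methyl-2-oxobutanoate; 2 allyl bromide
Product: 5 ethyl 3,3-dimethyl-2-oxohex-5-enoate, via sodium enolate 3 (not isolated), via O-allyl enol ether 4 (not isolated)
Conditions: NaH, DMF, 0 °C; 2, rt; then 140 °C
Reagents that add atoms: none
Why: O-allylation of the tetrasubstituted enolate followed by thermal Claisen rearrangement ([3,3]-sigmatropic shift) moves the allyl group to carbon and creates the quaternary gem-dimethyl carbon (future C1), any directly C-allylated material being the same product.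

Step 2
Reactants: 5 ethyl 3,3-dimethyl-2-oxohex-5-enoate
Product: 7 ethyl 3,3-dimethyl-2,5-dioxopentanoate, via ozonide 6 (not isolated)
Conditions: O3, CH2Cl2, −78 °C; then Me2S, −78 °C → rt
Reagents that add atoms: ozone, O=[O+][O-]
Why: Ozonolysis with reductive work-up cleaves the only C=C bond to the aldehyde (future C3) and leaves the hindered keto ester untouched.

Step 3
Reactants: 7 ethyl 3,3-dimethyl-2,5-dioxopentanoate; 8 acetone
Product: 9 ethyl (5S)-5-hydroxy-3,3-dimethyl-2,7-dioxooctanoate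
Conditions: (S)-proline (30 mol %), acetone–DMSO 4:1, 4 °C → rt
Reagents that add atoms: none
Why: Proline-catalysed direct (enamine) aldol addition of acetone to the unhindered aldehyde, the neopentyl-flanked keto ester staying inert; the hydrogen-bonded Houk–List transition state gives the same facial sense as the (R)-aldols of branched aldehydes, which is (5S) here by CIP priorities and becomes C3 of ring B.

Step 4
Reactants: 9 ethyl (5S)-5-hydroxy-3,3-dimethyl-2,7-dioxooctanoate
Product: 11 (1S,4S,5R)-4,5-dihydroxy-5,8,8-trimethyl-2-oxabicyclo[2.2.2]octan-3-one, via keto lactone 10 (not isolated)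
Conditions: PPTS (5 mol %), PhMe, 60 °C, −EtOH; evaporate; then SmI2 (2.5 equiv), HMPA, THF, −78 → −20 °C; H2O
Reagents that add atoms: none
Why: Proposed new method: acid-catalysed transesterification closes the six-membered keto lactone 10, whose ketone is reduced by SmI2 to a ketyl that adds through a boat-like six-membered transition state to the pendant methyl ketone, so the lactone ring and carbocycle B form in one operation; the lactone bridge forces C7 cis to O3 and so fixes C6, and under non-chelating HMPA conditions the ketone methyl should take the open side over the lactone bridge while its oxygen faces the gem-dimethyl bridge, which is the cis-5,6-diol (5R); the closest known reaction types are the SmI2 intramolecular pinacol coupling of keto esters bearing a second carbonyl and SmI2 reductive cascade cyclisations that close two rings.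

Step 5
Reactants: 11 (1S,4S,5R)-4,5-dihydroxy-5,8,8-trimethyl-2-oxabicyclo[2.2.2]octan-3-one; 12 ethyl (2E)-4-(diethoxyphosphoryl)-3-methylbut-2-enoate
Product: 15 ethyl (2E,4E)-3-methyl-5-[(1S,2R,4S)-1,2,4-trihydroxy-2,6,6-trimethylcyclohexyl]penta-2,4-dienoate, via bridged lactol 13 (not isolated), via lithiated phosphonate 14 (not isolated)
Conditions: iBu2AlH (3.3 equiv), CH2Cl2, −78 °C; then 14 (from 12, LiN(SiMe3)2, THF, −78 °C; 4 equiv), −78 °C → rt; aq. potassium sodium tartrate
Reagents that add atoms: none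
Why: One-pot half-reduction of the lactone and Horner–Wadsworth–Emmons olefination of the open hydroxy aldehyde form of the lactol gives the (E)-C7=C8 bond under thermodynamic control and frees the C3 hydroxyl without touching the three stereocentres.

Step 6
Reactants: 15 ethyl (2E,4E)-3-methyl-5-[(1S,2R,4S)-1,2,4-trihydroxy-2,6,6-trimethylcyclohexyl]penta-2,4-dienoate
Product: 16 (1S,2R,4S)-1-[(1E,3E)-5-hydroxy-3-methylpenta-1,3-dien-1-yl]-2,6,6-trimethylcyclohexane-1,2,4-triol
Conditions: iBu2AlH (6 equiv), CH2Cl2, −78 → 0 °C; aq. potassium sodium tartrate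
Reagents that add atoms: none
Why: iBu2AlH 1,2-reduction of the dienoate gives the primary allylic alcohol, the excess hydride being consumed by the three hydroxyls, and no stereocentre is involved.

Step 7
Reactants: 16 (1S,2R,4S)-1-[(1E,3E)-5-hydroxy-3-methylpenta-1,3-dien-1-yl]-2,6,6-trimethylcyclohexane-1,2,4-triol
Product: 17 [(2E,4E)-3-methyl-5-[(1S,2R,4S)-1,2,4-trihydroxy-2,6,6-trimethylcyclohexyl]penta-2,4-dien-1-yl]triphenylphosphonium bromide
Conditions: Ph3P·HBr (1.05 equiv), MeOH–CH2Cl2 1:1, 0 °C → rt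
Reagents that add atoms: triphenylphosphonium bromide, [Br-].[PH+](c1ccccc1)(c1ccccc1)c1ccccc1
Why: Allylic phosphonium salt formation by substitution of the protonated primary allylic alcohol at C11 under weakly acidic conditions that should spare the tertiary 5,6-diol and the secondary alcohol, the 9E geometry being the thermodynamic one.

Step 8
Reactants: 18 (4R,6R)-4-hydroxy-2,2,6-trimethylcyclohexan-1-one (actinol); 19 (2E)-3-methylpent-2-en-4-yn-1-ol
Product: 21 (1S,4R,6R)-1-[(3E)-5-hydroxy-3-methylpent-3-en-1-yn-1-yl]-2,2,6-trimethylcyclohexane-1,4-diol (major C1 epimer shown), via di-Grignard reagent 20 (not isolated)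
Conditions: 19 (2.5 equiv), EtMgBr (5 equiv), THF, 0 → 40 °C; then 18, rt → 45 °C; H2O
Reagents that add atoms: none
Why: 1,2-addition of the alkynyl Grignard reagent (dianion of the enynol, Isler-type alkynylation) to the hindered ketone, mainly by axial attack; the new carbinol centre is removed in step 9, and the C4 centre of 18 (future C3') is untouched.

Step 9
Reactants: 21 (1S,4R,6R)-1-[(3E)-5-hydroxy-3-methylpent-3-en-1-yn-1-yl]-2,2,6-trimethylcyclohexane-1,4-diol
Product: 24 (2E)-5-[(4R)-4-acetoxy-2,6,6-trimethylcyclohex-1-en-1-yl]-3-methylpent-2-en-4-yn-1-yl acetate, via diacetate 22 (not isolated), via dichlorophosphate 23 (not isolated)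
Conditions: Ac2O (2.5 equiv), pyridine, 0 °C → rt; then POCl3 (3 equiv), 0 → 60 °C
Reagents that add atoms: acetic anhydride, CC(=O)OC(C)=O
Why: Selective acetylation of the primary and secondary hydroxyls, then POCl3–pyridine dehydration of the tertiary propargylic alcohol, which can only lose the C5' hydrogen and so gives the tetrasubstituted C5'=C6' enyne while erasing the methyl-bearing stereocentre of actinol as planned.

Step 10
Reactants: 24 (2E)-5-[(4R)-4-acetoxy-2,6,6-trimethylcyclohex-1-en-1-yl]-3-methylpent-2-en-4-yn-1-yl acetate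
Product: 25 (1R)-4-[(3E)-5-hydroxy-3-methylpent-3-en-1-yn-1-yl]-3,5,5-trimethylcyclohex-3-en-1-ol
Conditions: K2CO3 (0.2 equiv), MeOH, rt
Reagents that add atoms: none
Why: Base-catalysed transesterification (methanolysis) removes both acetates without affecting the enyne or the stereocentre.

Step 11
Reactants: 25 (1R)-4-[(3E)-5-hydroxy-3-methylpent-3-en-1-yn-1-yl]-3,5,5-trimethylcyclohex-3-en-1-ol
Product: 26 [(2E)-5-[(4R)-4-hydroxy-2,6,6-trimethylcyclohex-1-en-1-yl]-3-methylpent-2-en-4-yn-1-yl]triphenylphosphonium bromide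
Conditions: Ph3P·HBr (1.0 equiv), MeOH, 0 °C → rt
Reagents that add atoms: triphenylphosphonium bromide, [Br-].[PH+](c1ccccc1)(c1ccccc1)c1ccccc1
Why: Allylic phosphonium salt formation at the primary allylic alcohol only (the secondary homoallylic alcohol is inert), with the 9'E geometry retained.

Step 12
Reactants: 26 [(2E)-5-[(4R)-4-hydroxy-2,6,6-trimethylcyclohex-1-en-1-yl]-3-methylpent-2-en-4-yn-1-yl]triphenylphosphonium bromide; 27 (2E,4E,6E)-2,7-dimethylocta-2,4,6-trienedial
Product: 29 (2E,4E,6E,8E,10E)-13-[(4R)-4-hydroxy-2,6,6-trimethylcyclohex-1-en-1-yl]-2,7,11-trimethyltrideca-2,4,6,8,10-pentaen-12-ynal, via ylide 28 (not isolated)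
Conditions: 27 (3 equiv), NaOMe (1.1 equiv), CH2Cl2–MeOH, −10 °C → rt; then EtOH, 60 °C
Reagents that add atoms: none
Why: Wittig olefination of the semistabilised ylide with an excess of the symmetrical dialdehyde gives the mono-adduct, and the hindered Z isomer of the new C11'=C12' bond is isomerised thermally to E.

Step 13
Reactants: 17 [(2E,4E)-3-methyl-5-[(1S,2R,4S)-1,2,4-trihydroxy-2,6,6-trimethylcyclohexyl]penta-2,4-dien-1-yl]triphenylphosphonium bromide; 29 (2E,4E,6E,8E,10E)-13-[(4R)-4-hydroxy-2,6,6-trimethylcyclohex-1-en-1-yl]-2,7,11-trimethyltrideca-2,4,6,8,10-pentaen-12-ynal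
Product: 31 all-E (3S,5R,6S,3'R)-7',8'-didehydro-5,6-dihydro-β,β-carotene-3,5,6,3'-tetrol (CNP0160593.2), via ylide 30 (not isolated)
Conditions: NaOMe (1.2 equiv), CH2Cl2–MeOH, 0 °C → rt; then EtOH, 60 °C; crystallisation
Reagents that add atoms: none
Why: The second Wittig olefination joins the halves at C11=C12 with free hydroxyls tolerated, and thermal isomerisation of the hindered 11Z isomer gives the all-E target with all four stereocentres carried through unchanged.

**Compound list**

1 | ethyl 3-methyl-2-oxobutanoate | CCOC(=O)C(=O)C(C)C | starting material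
2 | allyl bromide | C=CCBr | starting material
3 | sodium 1-ethoxy-3-methyl-1-oxobut-2-en-2-olate | CCOC(=O)C([O-])=C(C)C.[Na+] | intermediate (not isolated)
4 | ethyl 3-methyl-2-(prop-2-en-1-yloxy)but-2-enoate | CCOC(=O)C(OCC=C)=C(C)C | intermediate (not isolated)
5 | ethyl 3,3-dimethyl-2-oxohex-5-enoate | CCOC(=O)C(=O)C(C)(C)CC=C | intermediate
6 | ethyl 3,3-dimethyl-2-oxo-4-(1,2,4-trioxolan-3-yl)butanoate | CCOC(=O)C(=O)C(C)(C)CC1OCOO1 | intermediate (not isolated)
7 | ethyl 3,3-dimethyl-2,5-dioxopentanoate | CCOC(=O)C(=O)C(C)(C)CC=O | intermediate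
8 | acetone | CC(C)=O | starting material
9 | ethyl (5S)-5-hydroxy-3,3-dimethyl-2,7-dioxooctanoate (open form; in equilibrium with its five-membered hemiketal) | CCOC(=O)C(=O)C(C)(C)C[C@H](O)CC(C)=O | intermediate
10 | (6S)-4,4-dimethyl-6-(2-oxopropyl)oxane-2,3-dione | O=C1O[C@H](CC(C)=O)CC(C)(C)C1=O | intermediate (not isolated)
11 | (1S,4S,5R)-4,5-dihydroxy-5,8,8-trimethyl-2-oxabicyclo[2.2.2]octan-3-one | O=C1O[C@@H]2C[C@@](C)(O)[C@@]1(O)C(C)(C)C2 | intermediate
12 | ethyl (2E)-4-(diethoxyphosphoryl)-3-methylbut-2-enoate | CCOC(=O)/C=C(C)/CP(=O)(OCC)OCC | starting material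
13 | (1S,4S,5R)-5,8,8-trimethyl-2-oxabicyclo[2.2.2]octane-3,4,5-triol (both C3 epimers) | OC1O[C@@H]2C[C@@](C)(O)[C@@]1(O)C(C)(C)C2 | intermediate (not isolated)
14 | lithium salt of 12 (carbanion at the phosphorus-bearing carbon) | [Li+].CCOC(=O)/C=C(C)/[CH-]P(=O)(OCC)OCC | intermediate (not isolated)
15 | ethyl (2E,4E)-3-methyl-5-[(1S,2R,4S)-1,2,4-trihydroxy-2,6,6-trimethylcyclohexyl]penta-2,4-dienoate | CCOC(=O)/C=C(C)/C=C/[C@]1(O)C(C)(C)C[C@H](O)C[C@@]1(C)O | intermediate
16 | (1S,2R,4S)-1-[(1E,3E)-5-hydroxy-3-methylpenta-1,3-dien-1-yl]-2,6,6-trimethylcyclohexane-1,2,4-triol | OC/C=C(C)/C=C/[C@]1(O)C(C)(C)C[C@H](O)C[C@@]1(C)O | intermediate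
17 | [(2E,4E)-3-methyl-5-[(1S,2R,4S)-1,2,4-trihydroxy-2,6,6-trimethylcyclohexyl]penta-2,4-dien-1-yl]triphenylphosphonium bromide | [Br-].c1ccccc1[P+](c1ccccc1)(c1ccccc1)C/C=C(C)/C=C/[C@]2(O)C(C)(C)C[C@H](O)C[C@@]2(C)O | intermediate
18 | (4R,6R)-4-hydroxy-2,2,6-trimethylcyclohexan-1-one | O=C1[C@H](C)C[C@@H](O)CC1(C)C | starting material
19 | (2E)-3-methylpent-2-en-4-yn-1-ol | C#C/C(C)=C/CO | starting material
20 | bromomagnesium alkynide–alkoxide of 19 (BrMgC≡C–C(Me)=CH–CH2OMgBr) | Br[Mg]OC/C=C(C)/C#C[Mg]Br | intermediate (not isolated)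
21 | (1S,4R,6R)-1-[(3E)-5-hydroxy-3-methylpent-3-en-1-yn-1-yl]-2,2,6-trimethylcyclohexane-1,4-diol (major C1 epimer) | OC/C=C(C)/C#C[C@]1(O)[C@H](C)C[C@@H](O)CC1(C)C | intermediate
22 | primary and secondary diacetate of 21 (tertiary OH free) | CC(=O)OC/C=C(C)/C#C[C@]1(O)[C@H](C)C[C@@H](OC(C)=O)CC1(C)C | intermediate (not isolated)
23 | tertiary dichlorophosphate of 22 | CC(=O)OC/C=C(C)/C#C[C@]1(OP(=O)(Cl)Cl)[C@H](C)C[C@@H](OC(C)=O)CC1(C)C | intermediate (not isolated)
24 | (2E)-5-[(4R)-4-acetoxy-2,6,6-trimethylcyclohex-1-en-1-yl]-3-methylpent-2-en-4-yn-1-yl acetate | CC(=O)OC/C=C(C)/C#CC1=C(C)C[C@@H](OC(C)=O)CC1(C)C | intermediate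
25 | (1R)-4-[(3E)-5-hydroxy-3-methylpent-3-en-1-yn-1-yl]-3,5,5-trimethylcyclohex-3-en-1-ol | OC/C=C(C)/C#CC1=C(C)C[C@@H](O)CC1(C)C | intermediate
26 | [(2E)-5-[(4R)-4-hydroxy-2,6,6-trimethylcyclohex-1-en-1-yl]-3-methylpent-2-en-4-yn-1-yl]triphenylphosphonium bromide | [Br-].c1ccccc1[P+](c1ccccc1)(c1ccccc1)C/C=C(C)/C#CC2=C(C)C[C@@H](O)CC2(C)C | intermediate
27 | (2E,4E,6E)-2,7-dimethylocta-2,4,6-trienedial | O=C/C(C)=C/C=C/C=C(C)/C=O | starting material
28 | phosphorus ylide of 26 | c1ccccc1P(c1ccccc1)(c1ccccc1)=C/C=C(C)/C#CC2=C(C)C[C@@H](O)CC2(C)C | intermediate (not isolated)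
29 | (2E,4E,6E,8E,10E)-13-[(4R)-4-hydroxy-2,6,6-trimethylcyclohex-1-en-1-yl]-2,7,11-trimethyltrideca-2,4,6,8,10-pentaen-12-ynal | O=C/C(C)=C/C=C/C=C(C)/C=C/C=C(C)/C#CC1=C(C)C[C@@H](O)CC1(C)C | intermediate
30 | phosphorus ylide of 17 | c1ccccc1P(c1ccccc1)(c1ccccc1)=C/C=C(C)/C=C/[C@]2(O)C(C)(C)C[C@H](O)C[C@@]2(C)O | intermediate (not isolated)
31 | all-E (3S,5R,6S,3'R)-7',8'-didehydro-5,6-dihydro-β,β-carotene-3,5,6,3'-tetrol | CC1=C(C#C/C(C)=C/C=C/C(C)=C/C=C/C=C(C)/C=C/C=C(C)/C=C/[C@]2(O)C(C)(C)C[C@H](O)C[C@@]2(C)O)C(C)(C)C[C@H](O)C1 | target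

**Step count and risks**

Total step count: 13. Longest linear sequence: 8 steps (steps 1–7 and 13, from 1 to 31).

The three steps most likely to fail are 4, 5 and 7.

Step 4 is unprecedented on this substrate. The ketyl may simply be reduced, or the C5 epimer may form if samarium chelation wins over sterics. The fallback takes ring B from the chiral pool and replaces steps 1–6. It sets out from 18. Silylation with Me3SiCl, Et3N and NaI in MeCN gives (4R)-2,6,6-trimethyl-1,4-bis(trimethylsilyloxy)cyclohex-1-ene F1. Rubottom oxidation (mCPBA, NaHCO3, CH2Cl2, 0 °C; then citric acid, MeOH) on the face anti to the C3 silyloxy group gives (2R,4S)-2,4-dihydroxy-2,6,6-trimethylcyclohexan-1-one F2. Addition of an excess of the reagent 20 by axial attack, anti to the axial C5 hydroxyl and the axial C1 methyl, gives (1R,2R,4S)-1-[(3E)-5-hydroxy-3-methylpent-3-en-1-yn-1-yl]-2,6,6-trimethylcyclohexane-1,2,4-triol F3. Hydroxyl-directed trans-hydroalumination with NaAlH2(OCH2CH2OMe)2 (THF, 0 °C → rt) then gives the (E)-alkene, and the fallback comes back to the route at 16.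

Step 5 may fail because the bridged lactol opens poorly, or because the open β-hydroxy aldehyde undergoes retro-aldol cleavage under the basic olefination conditions. The fallback builds the chain the ionone way without base and replaces steps 5–7. It sets out from 11, which is reduced with iBu2AlH and the lactol 13 is isolated. A neutral Wittig reaction with the stabilised ylide Ph3P=CHCOCH3 (PhMe, 90 °C) gives (3E)-4-[(1S,2R,4S)-1,2,4-trihydroxy-2,6,6-trimethylcyclohexyl]but-3-en-2-one F4. An excess of CH2=CHMgBr (THF, −20 °C) gives (1E)-3-methyl-1-[(1S,2R,4S)-1,2,4-trihydroxy-2,6,6-trimethylcyclohexyl]penta-1,4-dien-3-ol F5. Ph3P·HBr in MeOH converts this tertiary vinyl carbinol with allylic transposition into the 9E phosphonium salt, and the fallback comes back to the route at 17.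

Step 7 may fail because the tertiary allylic C6 hydroxyl can ionise under HBr (dehydration or pinacol-type shift). The fallback inverts the polarity of the last coupling and replaces steps 7 and 13. It sets out from 16 and 29. Oxidation of 16 with MnO2 (CH2Cl2, rt) gives (2E,4E)-3-methyl-5-[(1S,2R,4S)-1,2,4-trihydroxy-2,6,6-trimethylcyclohexyl]penta-2,4-dienal F6. Reduction of 29 with NaBH4 (MeOH, 0 °C) gives (2E,4E,6E,8E,10E)-13-[(4R)-4-hydroxy-2,6,6-trimethylcyclohex-1-en-1-yl]-2,7,11-trimethyltrideca-2,4,6,8,10-pentaen-12-yn-1-ol F7. Ph3P·HBr converts it into the corresponding C25 triphenylphosphonium bromide F8, which has no tertiary alcohol. A Wittig reaction of F8 with F6 (NaOMe, CH2Cl2–MeOH; then EtOH, 60 °C) brings the fallback back to the route at 31.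

**Further compounds**

F1 | step 4 | (4R)-2,6,6-trimethyl-1,4-bis(trimethylsilyloxy)cyclohex-1-ene | C[Si](C)(C)OC1=C(C)C[C@@H](O[Si](C)(C)C)CC1(C)C
F2 | step 4 | (2R,4S)-2,4-dihydroxy-2,6,6-trimethylcyclohexan-1-one | O=C1[C@](C)(O)C[C@@H](O)CC1(C)C
F3 | step 4 | (1R,2R,4S)-1-[(3E)-5-hydroxy-3-methylpent-3-en-1-yn-1-yl]-2,6,6-trimethylcyclohexane-1,2,4-triol | OC/C=C(C)/C#C[C@]1(O)C(C)(C)C[C@H](O)C[C@@]1(C)O
F4 | step 5 | (3E)-4-[(1S,2R,4S)-1,2,4-trihydroxy-2,6,6-trimethylcyclohexyl]but-3-en-2-one | CC(=O)/C=C/[C@]1(O)C(C)(C)C[C@H](O)C[C@@]1(C)O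
F5 | step 5 | (1E)-3-methyl-1-[(1S,2R,4S)-1,2,4-trihydroxy-2,6,6-trimethylcyclohexyl]penta-1,4-dien-3-ol (both C3 epimers) | C=CC(C)(O)/C=C/[C@]1(O)C(C)(C)C[C@H](O)C[C@@]1(C)O
F6 | step 7 | (2E,4E)-3-methyl-5-[(1S,2R,4S)-1,2,4-trihydroxy-2,6,6-trimethylcyclohexyl]penta-2,4-dienal | O=C/C=C(C)/C=C/[C@]1(O)C(C)(C)C[C@H](O)C[C@@]1(C)O
F7 | step 7 | (2E,4E,6E,8E,10E)-13-[(4R)-4-hydroxy-2,6,6-trimethylcyclohex-1-en-1-yl]-2,7,11-trimethyltrideca-2,4,6,8,10-pentaen-12-yn-1-ol | OC/C(C)=C/C=C/C=C(C)/C=C/C=C(C)/C#CC1=C(C)C[C@@H](O)CC1(C)C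
F8 | step 7 | [(2E,4E,6E,8E,10E)-13-[(4R)-4-hydroxy-2,6,6-trimethylcyclohex-1-en-1-yl]-2,7,11-trimethyltrideca-2,4,6,8,10-pentaen-12-yn-1-yl]triphenylphosphonium bromide | [Br-].c1ccccc1[P+](c1ccccc1)(c1ccccc1)C/C(C)=C/C=C/C=C(C)/C=C/C=C(C)/C#CC2=C(C)C[C@@H](O)CC2(C)C
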